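**Assumptions:** The SMILES has no stereocenters, so no stereochemistry has to be set. I read the acyl chain as 30 carbons including the carbonyl carbon (triacontanoate). The target is therefore tyrosol 4-hydroxyphenethyl triacontanoate, C38H68O3. The only ring is the benzene ring, which comes from the starting material.

## Retrosynthetic overview
1. Remove the phenol protecting group (aryl TBS ether) from the last intermediate to reach the target.
2. Disconnect the primary ester C–O bond by an anti-Markovnikov hydroacyloxylation of 4-(TBSO)styrene with triacontanoic acid. This is the proposed new step, and it avoids any need to differentiate the two OH groups of tyrosol.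
3. Make the styrene from 4-hydroxybenzaldehyde by O-silylation and then Wittig methylenation.
4. No new rings are formed; the existing benzene ring is carried through.

## Route

**Step 1**
Reactants: 1 (4-hydroxybenzaldehyde); 2 (tert-butyldimethylsilyl chloride)
Product: 3 (4-(tert-butyldimethylsilyloxy)benzaldehyde)
Conditions: TBSCl (1.1 equiv), imidazole (2 equiv), DMF, 0 °C → rt, 3 h
Reagents that add atoms: TBSCl, CC(C)(C)[Si](C)(C)Cl
Why: Standard silylation of a phenol. The aldehyde is untouched, and the TBS group survives the Wittig step and is later removed under non-reducing, non-acidic conditions.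

**Step 2**
Reactants: 3; 4 (methyltriphenylphosphonium bromide)
Product: 5 (4-(tert-butyldimethylsilyloxy)styrene)
Conditions: Ph3PCH3Br (1.3 equiv), KOtBu (1.2 equiv), THF, 0 °C → rt, 2 h; stabilise the product with BHT and use it promptly
Reagents that add atoms: methyltriphenylphosphonium bromide, C[P+](c1ccccc1)(c1ccccc1)c1ccccc1.[Br-]
Why: Wittig methylenation of an aryl aldehyde. The slight deficit of base relative to the phosphonium salt leaves no free alkoxide to cleave the aryl silyl ether.

**Step 3**
Reactants: 5 (4-(TBSO)styrene, 1.5 equiv); 6 (triacontanoic acid, 1.0 equiv)
Product: 7 (4-(TBSO)phenethyl triacontanoate)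
Conditions: 9-Mesityl-3,6-di-tert-butyl-10-phenylacridinium BF4 (2.5 mol%), PhSSPh (5 mol%), 2,4,6-collidine (10 mol%), 1,2-DCE, 0.05 M in acid, 50 °C, blue LEDs (450 nm), 24 h; add 5 slowly by syringe pump
Reagents that add atoms: none (the acid 6 is the reactant; the catalysts and base do not appear in the product)
Why: Proposed new method: excited acridinium oxidises the electron-rich 4-silyloxystyrene (about +1.3 V) to its radical cation. The collidinium-buffered C30 carboxylate adds at the unsubstituted terminal carbon, giving the stabilised benzylic radical, and ArSH (from PhSSPh) transfers H• to give the primary phenethyl ester. The closest known reaction is photoredox anti-Markovnikov hydro-acyloxylation of alkenes via alkene radical cations. The new aspects are a *p*-silyloxystyrene (an easily oxidised and easily dimerised radical cation) and a very lipophilic, poorly soluble C30 fatty acid. These are handled by hot DCE, slow alkene addition and catalytic buffering base. No stereocenter is formed, and the primary C–O bond forms regiospecifically without acylating any free phenol.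

**Step 4**
Reactants: 7
Product: 8 (target, 4-hydroxyphenethyl triacontanoate)
Conditions: TBAF (1 M in THF, 1.5 equiv), AcOH (1.5 equiv), THF, 0 °C → rt, 2 h; then recrystallise
Reagents that add atoms: none (H replaces the silyl group)
Why: Fluoride cleaves the aryl Si–O bond. AcOH buffering prevents phenoxide-mediated transesterification or ester hydrolysis, and the ester and benzene ring are untouched.

## Compound list
1 | 4-hydroxybenzaldehyde | O=Cc1ccc(O)cc1 | starting material
2 | tert-butyldimethylsilyl chloride | CC(C)(C)[Si](C)(C)Cl | starting material (reagent)
3 | 4-(tert-butyldimethylsilyloxy)benzaldehyde | O=Cc1ccc(O[Si](C)(C)C(C)(C)C)cc1 | intermediate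
4 | methyltriphenylphosphonium bromide | C[P+](c1ccccc1)(c1ccccc1)c1ccccc1.[Br-] | starting material (reagent)
5 | 4-(tert-butyldimethylsilyloxy)styrene | C=Cc1ccc(O[Si](C)(C)C(C)(C)C)cc1 | intermediate
6 | triacontanoic acid | CCCCCCCCCCCCCCCCCCCCCCCCCCCCCC(=O)O | starting material
7 | 4-(TBSO)phenethyl triacontanoate | CCCCCCCCCCCCCCCCCCCCCCCCCCCCCC(=O)OCCc1ccc(O[Si](C)(C)C(C)(C)C)cc1 | intermediate
8 | Basalethanolide B (4-hydroxyphenethyl triacontanoate) | CCCCCCCCCCCCCCCCCCCCCCCCCCCCCC(=O)OCCc1ccc(O)cc1 | target

## Totals
Total steps: 4. Longest linear sequence: 4 (1 → 3 → 5 → 7 → 8).

## Three steps most likely to fail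
1. **Step 3 (proposed new step).** The styrene radical cation may dimerise or polymerise, and the C30 acid is poorly soluble.
   Fallback (known chemistry): hydroborate 5 with 9-BBN and oxidise with NaBO3 to give 2-(4-TBSO-phenyl)ethanol. Acylate this with triacontanoyl chloride (from 6 and oxalyl chloride), pyridine/DMAP, in toluene at 60 °C, then carry on to Step 4.
2. **Step 2.** The aryl TBS ether may be partly cleaved by base, or the styrene may polymerise on storage.
   Fallback: skip the Wittig and make the styrene by Suzuki coupling of 4-bromophenol TBS ether with potassium vinyltrifluoroborate (Pd(dppf)Cl2, Cs2CO3, aqueous THF).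
3. **Step 4.** The C30 ester is poorly soluble, and the TBAF conditions may cause partial transesterification.
   Fallback: use a benzyl ether as the phenol protecting group from the start (BnBr in Step 1, 4-benzyloxystyrene carried through Step 3). Remove it at the end by H2 and Pd(OH)2/C in warm THF/EtOAc, after thorough removal of sulfur-containing residues.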